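**Plan**
- Retrosynthesis: the two phenols are unmasked last and the C3/C4 hydroxymethyl arms are traced back to a cis-fused γ-alkoxy-butyrolactone. The tetrahydrofuran (O1, C2–C5) is then cut at C2–C3 and C4–C5 into an ArCH–O–CHAr carbonyl ylide and a Z-enoate.
- Enabling feature: the ring carries 2,5-trans aryl groups (C2 aryl cis to the C3 arm, C5 aryl trans to the C4 arm) and 3,4-cis hydroxymethyl groups. This is the pattern an S-shaped ylide leaves when it adds suprafacially to a cis alkene.
- Forward, dipole half: vanillin 1 → silyl ether 2 → E-stilbene 3 → trans-oxirane 4. Dipolarophile half: furfural 5 → (endoperoxide 6) → lactol 7, acetalised with (−)-menthol 8 to butenolide 9.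
- Ring order: the oxirane is opened by light to ylide 10, whose cycloaddition to 9 closes the tetrahydrofuran onto the lactone (bicycle 11). Hydride then opens the lactone to diol 12 and fluoride frees the phenols to give target 13.
- Stereochemistry: disrotatory photo-opening of the trans-oxirane gives 2,5-trans and the ring alkene gives 3,4-cis. The menthyloxy acetal of 9 (anti attack plus orientation of the ylide) sets the absolute configuration and is lost as menthol.

Key step: step 6

Assumption: the trans-oxirane is used as its racemate, because both of its stereocentres vanish in the planar ylide; the phenols travel as triisopropylsilyl ethers, chosen because they do not respond to the irradiation and come off without acid or hydrogenolysis.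

**Step 1**
Reactants: 1 vanillin
Product: 2 3-methoxy-4-(triisopropylsilyloxy)benzaldehyde
Conditions: TIPSCl, imidazole, DMF, rt
Reagents that add atoms: triisopropylsilyl chloride, CC(C)[Si](Cl)(C(C)C)C(C)C
Why: Imidazole-promoted O-silylation of the phenol; the bulky aryl silyl ether should tolerate low-valent titanium, dioxirane, UV light and hydride.

**Step 2**
Reactants: 2 3-methoxy-4-(triisopropylsilyloxy)benzaldehyde (two molecules)
Product: 3 (E)-1,2-bis[3-methoxy-4-(triisopropylsilyloxy)phenyl]ethene
Conditions: TiCl4, Zn, pyridine, THF, 0 °C then reflux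
Reagents that add atoms: none
Why: McMurry reductive coupling of an aromatic aldehyde, which should give the thermodynamically preferred E-stilbene; pyridine tempers the Lewis acidity so the silyl ethers stay on.

**Step 3**
Reactants: 3 (E)-1,2-bis[3-methoxy-4-(triisopropylsilyloxy)phenyl]ethene
Product: 4 trans-2,3-bis[3-methoxy-4-(triisopropylsilyloxy)phenyl]oxirane (racemic)
Conditions: DMDO, acetone, −20 °C → 0 °C; evaporation in the cold, base-washed glassware
Reagents that add atoms: dimethyldioxirane, CC1(C)OO1
Why: Dioxirane epoxidation is a concerted, stereospecific oxygen transfer, so the E-alkene becomes the trans-oxirane (both centres set relative to each other, racemic); the neutral reagent leaves only acetone and should spare the acid-labile electron-rich oxirane.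

**Step 4**
Reactants: 5 furfural
Product: 7 5-hydroxyfuran-2(5H)-one, via furfural endoperoxide 6 (not isolated)
Conditions: O2, rose bengal disodium salt (C20H2Cl4I4Na2O5, cat.), hν (visible), MeOH, rt
Reagents that add atoms: dioxygen, O=O
Why: Dye-sensitised singlet-oxygen [4+2] cycloaddition to the furan gives endoperoxide 6, which methanol cleaves with loss of the formyl carbon as methyl formate; the lactol centre of 7 is racemic and labile.

**Step 5**
Reactants: 7 5-hydroxyfuran-2(5H)-one; 8 (1R,2S,5R)-menthol
Product: 9 (5R)-5-[(1R,2S,5R)-menthyloxy]furan-2(5H)-one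
Conditions: p-TsOH (cat.), toluene, reflux, Dean–Stark; crystallisation from hexane, mother liquor re-equilibrated with p-TsOH and recrystallised
Reagents that add atoms: none
Why: Acid-catalysed acetalisation of the lactol; the acetal carbon epimerises under the acid and the (5R) diastereomer should crystallise selectively, so crystallisation-driven equilibration sets C5 under control of the menthyl group.

**Step 6**
Reactants: 4 trans-2,3-bis[3-methoxy-4-(triisopropylsilyloxy)phenyl]oxirane; 9 (5R)-5-[(1R,2S,5R)-menthyloxy]furan-2(5H)-one
Product: 11 (3R,3aS,4S,6S,6aR)-4,6-bis[3-methoxy-4-(triisopropylsilyloxy)phenyl]-3-[(1R,2S,5R)-menthyloxy]tetrahydro-1H,3H-furo[3,4-c]furan-1-one, via carbonyl ylide 10 (not isolated)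
Conditions: hν (300 nm lamps, quartz), 9 (5 equiv), degassed MeCN, −20 °C; chromatographic separation of diastereomers
Reagents that add atoms: none
Why: Light absorbed by the aryl-oxirane cleaves the ring C–C bond in the symmetry-allowed disrotatory sense, turning trans-oxirane 4 into the S-shaped (E,Z) carbonyl ylide 10, which then adds suprafacially across the enoate C=C of 9 in a concerted 1,3-dipolar [3+2] cycloaddition (ylide HOMO, butenolide LUMO). The closest known reaction is the photochemical trapping of ylides from 2,3-diaryloxiranes by maleates, fumarates and acrylates, and 5-alkoxybutenolides are established partners for other 1,3-dipoles. The tetrahydrofuran ring closes intermolecularly by forming both C–C bonds (C6–C6a and C3a–C4 of 11, C2–C3 and C4–C5 of the target) in one step, cis-fused to the lactone already present. C3a and C6a inherit the cis relation of the ring alkene and their absolute configuration follows from attack on the face anti to the menthyloxy group at the acetal carbon; C4 and C6 are trans to each other because the in/out geometry of 10 is carried over. To reach the right enantiomer the inward-aryl terminus must bond to the β-carbon in the endo arrangement (lactone tucked under C–O–C, away from the inward aryl), which is expected because the twisted inward aryl leaves the larger HOMO coefficient on its carbon to match the larger LUMO coefficient at the β-carbon, and the outward aryl then sits beside the flat carbonyl and not beside the acetal carbon. A fivefold excess of 9 at −20 °C should trap 10 before it recloses to the cis-oxirane or loses its geometry.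

**Step 7**
Reactants: 11 cycloadduct
Product: 12 [(2S,3S,4R,5S)-2,5-bis[3-methoxy-4-(triisopropylsilyloxy)phenyl]tetrahydrofuran-3,4-diyl]dimethanol
Conditions: LiAlH4, THF, 0 °C → rt; then H2O, aq NaOH
Reagents that add atoms: none
Why: Hydride reduction of the lactone carbonyl and of the aldehyde masked in the acyloxy acetal turns both carbons into primary alcohols and expels menthol; no bond to C2–C5 is touched, so the four ring stereocentres are kept.

**Step 8**
Reactants: 12 bis-silyl diol
Product: 13 [(2S,3S,4R,5S)-2,5-bis(4-hydroxy-3-methoxyphenyl)tetrahydrofuran-3,4-diyl]dimethanol (target; C2 carries the aryl cis to the C3 arm)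
Conditions: Bu4NF, AcOH, THF, 0 °C → rt
Reagents that add atoms: none
Why: Fluoride-driven cleavage of the aryl silyl ethers (Si–F bond formation); acetic acid keeps the phenols protonated so the para-hydroxybenzylic ring ethers are not opened through a quinone methide.

**Compound list**
1 | vanillin | COc1cc(C=O)ccc1O | starting material
2 | 3-methoxy-4-(triisopropylsilyloxy)benzaldehyde | COc1cc(C=O)ccc1O[Si](C(C)C)(C(C)C)C(C)C | intermediate
3 | (E)-1,2-bis[3-methoxy-4-(triisopropylsilyloxy)phenyl]ethene | COc1cc(/C=C/c2ccc(O[Si](C(C)C)(C(C)C)C(C)C)c(OC)c2)ccc1O[Si](C(C)C)(C(C)C)C(C)C | intermediate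
4 | trans-2,3-bis[3-methoxy-4-(triisopropylsilyloxy)phenyl]oxirane, racemate, (2S,3S) enantiomer drawn | COc1cc(ccc1O[Si](C(C)C)(C(C)C)C(C)C)[C@@H]1O[C@H]1c1ccc(O[Si](C(C)C)(C(C)C)C(C)C)c(OC)c1 | intermediate
5 | furfural | O=Cc1ccco1 | starting material
6 | furfural endoperoxide (2,3,7-trioxabicyclo[2.2.1]hept-5-ene-1-carbaldehyde), racemic | O=CC12C=CC(OO1)O2 | intermediate (not isolated)
7 | 5-hydroxyfuran-2(5H)-one, racemic and configurationally labile | O=C1C=CC(O)O1 | intermediate
8 | (1R,2S,5R)-menthol | CC(C)[C@@H]1CC[C@@H](C)C[C@H]1O | starting material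
9 | (5R)-5-[(1R,2S,5R)-menthyloxy]furan-2(5H)-one | O=C1C=C[C@H](O[C@@H]2C[C@H](C)CC[C@H]2C(C)C)O1 | intermediate
10 | S-shaped (E,Z) carbonyl ylide ArCH=O(+)–CH(−)Ar, Ar = 3-methoxy-4-(triisopropylsilyloxy)phenyl; one resonance form drawn, aryl on the C=O carbon outward, aryl on the carbanion carbon inward | COc1cc(ccc1O[Si](C(C)C)(C(C)C)C(C)C)/C=[O+]/[CH-]c1ccc(O[Si](C(C)C)(C(C)C)C(C)C)c(OC)c1 | intermediate (not isolated)
11 | (3R,3aS,4S,6S,6aR)-4,6-bis[3-methoxy-4-(triisopropylsilyloxy)phenyl]-3-[(1R,2S,5R)-menthyloxy]tetrahydro-1H,3H-furo[3,4-c]furan-1-one; cis-fused, C6 aryl (beside the carbonyl-bearing C6a) cis to the lactone, C4 aryl and menthyloxy on the convex face | COc1cc(ccc1O[Si](C(C)C)(C(C)C)C(C)C)[C@H]2O[C@H](c3ccc(O[Si](C(C)C)(C(C)C)C(C)C)c(OC)c3)[C@@H]4[C@H]2C(=O)O[C@H]4O[C@@H]5C[C@H](C)CC[C@H]5C(C)C | intermediate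
12 | [(2S,3S,4R,5S)-2,5-bis[3-methoxy-4-(triisopropylsilyloxy)phenyl]tetrahydrofuran-3,4-diyl]dimethanol | COc1cc(ccc1O[Si](C(C)C)(C(C)C)C(C)C)[C@H]2O[C@H](c3ccc(O[Si](C(C)C)(C(C)C)C(C)C)c(OC)c3)[C@@H](CO)[C@H]2CO | intermediate
13 | [(2S,3S,4R,5S)-2,5-bis(4-hydroxy-3-methoxyphenyl)tetrahydrofuran-3,4-diyl]dimethanol | COc1cc([C@H]2O[C@H](c3ccc(O)c(OC)c3)[C@@H](CO)[C@H]2CO)ccc1O | target

**Step count and risks**
Total step count: 8. Longest linear sequence: 6 steps (steps 1, 2, 3, 6, 7, 8 from vanillin).

Steps most likely to fail:

Step 6. The ylide may pair with the butenolide in the other orientation (outward-aryl terminus to the β-carbon), so that the diastereomer leading to the mirror-image tetrahydrofuran predominates. The ylide may also reclose to the cis-oxirane and reopen to the W-shaped ylide, giving 2,5-cis adducts. For the first failure the fallback uses the antipodal auxiliary, which turns the same preference into the wanted result. It sets out from lactol 7 and oxirane 4. Lactol 7 is acetalised with commercial (1S,2R,5S)-menthol under the conditions of step 5 to give (5S)-5-[(1S,2R,5S)-menthyloxy]furan-2(5H)-one F1. Irradiation of 4 with F1 as in step 6 should then give, through the same ylide 10, the adduct (3S,3aR,4S,6S,6aS)-4,6-bis[3-methoxy-4-(triisopropylsilyloxy)phenyl]-3-[(1S,2R,5S)-menthyloxy]tetrahydro-1H,3H-furo[3,4-c]furan-1-one F2. Its reduction with LiAlH4 as in step 7 releases the antipodal menthol and returns to the route at diol 12.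

Step 3. The very electron-rich oxirane may rearrange (Meinwald-type shift to the diarylacetaldehyde or deoxybenzoin) or be opened by adventitious acid during oxidation and isolation, and the arenes may be over-oxidised. The fallback builds the oxirane under basic conditions by sulfur-ylide chemistry and sets out from aldehyde 2. NaBH4 in MeOH gives [3-methoxy-4-(triisopropylsilyloxy)phenyl]methanol F3. PBr3 in Et2O at 0 °C converts it to 4-(bromomethyl)-2-methoxy-1-(triisopropylsilyloxy)benzene F4. F4 and tetrahydrothiophene form 1-[3-methoxy-4-(triisopropylsilyloxy)benzyl]tetrahydrothiophenium bromide F5. K2CO3 in MeCN–H2O deprotonates it to the benzylic sulfonium ylide F6 in the presence of a second portion of 2. Corey–Chaykovsky benzylidene transfer, trans-selective for such semi-stabilised ylides because betaine formation is reversible, should then give oxirane 4 directly, where the fallback rejoins the route.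

Step 2. The reductive coupling may stop at the pinacol stage, give E/Z mixtures, or strip the silyl ethers under the Lewis-acidic titanium conditions. The fallback replaces carbonyl coupling by olefin metathesis and sets out from aldehyde 2. Wittig methylenation with Ph3P=CH2 in THF gives 2-methoxy-1-(triisopropylsilyloxy)-4-vinylbenzene F7. Self-metathesis of F7 with second-generation Grubbs catalyst in CH2Cl2 at reflux, with ethylene swept out, should give the E-stilbene and returns to the route at 3.

**Further compounds**
F1 | step 6 | (5S)-5-[(1S,2R,5S)-menthyloxy]furan-2(5H)-one | O=C1C=C[C@@H](O[C@H]2C[C@@H](C)CC[C@@H]2C(C)C)O1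
F2 | step 6 | (3S,3aR,4S,6S,6aS)-4,6-bis[3-methoxy-4-(triisopropylsilyloxy)phenyl]-3-[(1S,2R,5S)-menthyloxy]tetrahydro-1H,3H-furo[3,4-c]furan-1-one | COc1cc(ccc1O[Si](C(C)C)(C(C)C)C(C)C)[C@H]2O[C@H](c3ccc(O[Si](C(C)C)(C(C)C)C(C)C)c(OC)c3)[C@H]4[C@@H]2C(=O)O[C@@H]4O[C@H]5C[C@@H](C)CC[C@@H]5C(C)C
F3 | step 3 | [3-methoxy-4-(triisopropylsilyloxy)phenyl]methanol | COc1cc(CO)ccc1O[Si](C(C)C)(C(C)C)C(C)C
F4 | step 3 | 4-(bromomethyl)-2-methoxy-1-(triisopropylsilyloxy)benzene | COc1cc(CBr)ccc1O[Si](C(C)C)(C(C)C)C(C)C
F5 | step 3 | 1-[3-methoxy-4-(triisopropylsilyloxy)benzyl]tetrahydrothiophenium bromide | COc1cc(C[S+]2CCCC2)ccc1O[Si](C(C)C)(C(C)C)C(C)C.[Br-]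
F6 | step 3 | [3-methoxy-4-(triisopropylsilyloxy)phenyl](tetrahydrothiophenium-1-yl)methanide | COc1cc([CH-][S+]2CCCC2)ccc1O[Si](C(C)C)(C(C)C)C(C)C
F7 | step 2 | 2-methoxy-1-(triisopropylsilyloxy)-4-vinylbenzene | COc1cc(C=C)ccc1O[Si](C(C)C)(C(C)C)C(C)C
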